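**Plan**
Retrosynthesis: the two central hydroxyls are masked as methyl ethers. The C3'–Br and C5'–Br bonds of both outer rings (rings A and C) are cut, each C4'–OH is traced back through diazonium and amine to a nitro group, and finally both O–C1' diaryl ether bonds are cut together.
Enabling feature: in rings A and C, C1' lies para to the oxygenated C4' and ortho to the C2' bromine. A nitro group at C4' therefore activates a C1'–F bond for SNAr, while the one bromine that no directing group could place is already in the building block.
Forward: no ring is made. Ring B comes from bromanil: its two carbonyl oxygens become the ether oxygens, two bromines stay and two are exchanged for OMe. Rings A and C are bought as one fluoronitroarene, and the three rings are joined in one two-directional step.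
After the coupling: nitro → amine → phenol, the new C4' hydroxyl steers bromine to C3' and C5', and BBr3 frees the central hydroquinone last, so bromine never meets an oxidisable ring B.
Stereochemistry: the target is achiral and has no stereocentre, so nothing has to be set.

Key step: step 3

Remark: primed locants count each outer ring from the ether carbon (C1'). Rotation about the aryl–oxygen bonds is taken as free at room temperature, so atropisomers are not considered.

**Step 1**
Reactants: 1 bromanil (2,3,5,6-tetrabromo-1,4-benzoquinone)
Product: 2 2,5-dibromo-3,6-dimethoxy-1,4-benzoquinone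
Conditions: NaOMe (2.05 equiv), MeOH, 0 °C → rt
Reagents that add atoms: sodium methoxide, [Na+].[O-]C
Why: Twofold addition–elimination (vinylogous acyl substitution) on a haloquinone, in which the first methoxy group turns the carbonyl it conjugates with into a vinylogous ester, so the second methoxide enters at C5 and gives the 2,5-dialkoxy-3,6-dihalo pattern typical of tetrahaloquinones.

**Step 2**
Reactants: 2 2,5-dibromo-3,6-dimethoxy-1,4-benzoquinone
Product: 3 2,5-dibromo-3,6-dimethoxybenzene-1,4-diol
Conditions: Na2S2O4, THF/H2O, rt, Ar
Reagents that add atoms: none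
Why: Dithionite reduction of a quinone to its hydroquinone is fast in aqueous–organic medium and leaves aryl bromides and methyl ethers untouched.

**Step 3**
Reactants: 3 2,5-dibromo-3,6-dimethoxybenzene-1,4-diol; 4 2-bromo-1-fluoro-4-nitrobenzene (2.3 equiv)
Product: 6 1,4-dibromo-2,5-dimethoxy-3,6-bis(2-bromo-4-nitrophenoxy)benzene, via mono-aryl ether phenol 5 (not isolated)
Conditions: Cs2CO3 (3 equiv), dry degassed DMSO, Ar, rt → 60 °C
Reagents that add atoms: none
Why: Carbonate deprotonates 3 one hydroxyl at a time, and each phenoxide adds to the fluorine-bearing C1' of 4 to give a Meisenheimer adduct whose charge rests on the para nitro group before fluoride is expelled (addition–elimination SNAr); the mono-ether 5 then repeats this at its remaining hydroxyl. The closest known reaction type is the twofold etherification of hydroquinones, hindered 2,5-di-tert-butylhydroquinone included, with 4-fluoronitrobenzene and a carbonate base in a dipolar aprotic solvent. No ring is closed and no stereocentre is made; the step forms the two O–C1' bonds. The selectivity needed is fluoride over bromide, and it is secured because fluorine is para to the nitro group and the better SNAr nucleofuge, whereas the C2' bromine is meta to it and the ring B bromines sit on an electron-rich ring. The OMe and Br flanking each phenoxide slow the attack, which is offset by the inductive pull of the ortho bromine in 4 and by the loosely paired caesium phenoxide in DMSO. Exclusion of air and a carbonate rather than a hydride base keep the easily oxidised dianion at low concentration, which limits reversion to quinone 2 and electron transfer to the nitroarene.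

**Step 4**
Reactants: 6 1,4-dibromo-2,5-dimethoxy-3,6-bis(2-bromo-4-nitrophenoxy)benzene
Product: 7 1,4-dibromo-2,5-dimethoxy-3,6-bis(4-amino-2-bromophenoxy)benzene
Conditions: Fe powder, NH4Cl, EtOH/THF/H2O, 75 °C
Reagents that add atoms: none
Why: Béchamp-type iron reduction of nitroarenes under near-neutral conditions works by electron transfer at the metal surface and, unlike hydrogenation over palladium, should not hydrogenolyse the four C–Br bonds.

**Step 5**
Reactants: 7 1,4-dibromo-2,5-dimethoxy-3,6-bis(4-amino-2-bromophenoxy)benzene
Product: 9 1,4-dibromo-2,5-dimethoxy-3,6-bis(2-bromo-4-hydroxyphenoxy)benzene, via bis(diazonium) hydrogen sulfate 8 (not isolated)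
Conditions: NaNO2 (2.05 equiv), H2SO4, AcOH/H2O, 0–5 °C; then Cu(NO3)2 (large excess), Cu2O (1 equiv per diazonium group), H2O, rt
Reagents that add atoms: water, O; sodium nitrite, [Na+].[O-]N=O (its nitrogen is held in 8 only); sulfuric acid, OS(=O)(=O)O (counter-ion of 8 only)
Why: Diazotisation followed by Sandmeyer-type copper-mediated hydroxydediazoniation, in which monovalent copper reduces each diazonium group to an aryl radical that divalent copper traps and water turns into the phenol at room temperature; the step comes before bromination because a diazonium group with free ortho positions has no activated ortho bromide to lose to water.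

**Step 6**
Reactants: 9 1,4-dibromo-2,5-dimethoxy-3,6-bis(2-bromo-4-hydroxyphenoxy)benzene
Product: 10 1,4-dibromo-2,5-dimethoxy-3,6-bis(2,3,5-tribromo-4-hydroxyphenoxy)benzene
Conditions: Br2 (4.2 equiv), AcOH/CH2Cl2, 0 °C → rt, dark
Reagents that add atoms: bromine, BrBr
Why: Electrophilic aromatic bromination of a phenol, in which each C4' hydroxyl directs to its ortho carbons C3' and C5' (para C1' is blocked, C6' is meta to OH), as in the exhaustive bromination of 3-bromophenol that also fills the site between OH and Br, while the hexasubstituted ring B has no free position and, still a dimethyl ether, cannot be oxidised to a quinone.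

**Step 7**
Reactants: 10 1,4-dibromo-2,5-dimethoxy-3,6-bis(2,3,5-tribromo-4-hydroxyphenoxy)benzene
Product: 11 2,5-dibromo-3,6-bis(2,3,5-tribromo-4-hydroxyphenoxy)benzene-1,4-diol (CNP0163357.0)
Conditions: BBr3 (8 equiv), CH2Cl2, −78 °C → rt; ice-water quench, acidic work-up under Ar
Reagents that add atoms: none
Why: BBr3 cleavage of aryl methyl ethers, in which boron binds the methoxy oxygen and bromide attacks the methyl carbon (SN2), a path closed to diaryl ether C–O bonds, so only the two methyl groups are lost and hydrolysis of the borates frees the central hydroquinone.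

**Compound list**
1 | bromanil (2,3,5,6-tetrabromo-1,4-benzoquinone) | O=C1C(Br)=C(Br)C(=O)C(Br)=C1Br | starting material
2 | 2,5-dibromo-3,6-dimethoxy-1,4-benzoquinone | COC1=C(Br)C(=O)C(OC)=C(Br)C1=O | intermediate
3 | 2,5-dibromo-3,6-dimethoxybenzene-1,4-diol | Oc1c(OC)c(Br)c(O)c(OC)c1Br | intermediate
4 | 2-bromo-1-fluoro-4-nitrobenzene | Fc1ccc(cc1Br)[N+](=O)[O-] | starting material
5 | 2,5-dibromo-4-(2-bromo-4-nitrophenoxy)-3,6-dimethoxyphenol (not isolated) | Oc1c(OC)c(Br)c(Oc2ccc(cc2Br)[N+](=O)[O-])c(OC)c1Br | intermediate
6 | 1,4-dibromo-2,5-dimethoxy-3,6-bis(2-bromo-4-nitrophenoxy)benzene | COc1c(Br)c(Oc2ccc(cc2Br)[N+](=O)[O-])c(OC)c(Br)c1Oc1ccc(cc1Br)[N+](=O)[O-] | intermediate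
7 | 1,4-dibromo-2,5-dimethoxy-3,6-bis(4-amino-2-bromophenoxy)benzene | COc1c(Br)c(Oc2ccc(N)cc2Br)c(OC)c(Br)c1Oc1ccc(N)cc1Br | intermediate
8 | bis(diazonium) bis(hydrogen sulfate) derived from 7 (not isolated) | COc1c(Br)c(Oc2ccc(cc2Br)[N+]#N)c(OC)c(Br)c1Oc1ccc(cc1Br)[N+]#N.OS(=O)(=O)[O-].OS(=O)(=O)[O-] | intermediate
9 | 1,4-dibromo-2,5-dimethoxy-3,6-bis(2-bromo-4-hydroxyphenoxy)benzene | COc1c(Br)c(Oc2ccc(O)cc2Br)c(OC)c(Br)c1Oc1ccc(O)cc1Br | intermediate
10 | 1,4-dibromo-2,5-dimethoxy-3,6-bis(2,3,5-tribromo-4-hydroxyphenoxy)benzene | COc1c(Br)c(Oc2cc(Br)c(O)c(Br)c2Br)c(OC)c(Br)c1Oc1cc(Br)c(O)c(Br)c1Br | intermediate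
11 | 2,5-dibromo-3,6-bis(2,3,5-tribromo-4-hydroxyphenoxy)benzene-1,4-diol | Oc1c(Br)cc(Oc2c(O)c(Br)c(Oc3cc(Br)c(O)c(Br)c3Br)c(O)c2Br)c(Br)c1Br | target

**Step count**
Total steps: 7.
Longest linear sequence: 7 (1 → 11). Compound 4 is bought and enters at step 3.

**Steps most likely to fail**

Step 3. The hydroquinone anion may be oxidised back to the quinone level, either by traces of air or by electron transfer to the nitroarene. The second substitution may also stall because of crowding around the remaining phenoxide.
- The fallback changes the activating group to formyl, a far poorer electron acceptor, and unmasks the hydroxyl by oxygen insertion instead of through nitrogen.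
- Setting out from 3, SNAr with commercial 3-bromo-4-fluorobenzaldehyde (O=Cc1ccc(F)c(Br)c1) and Cs2CO3 in degassed DMAc at about 110 °C should give 1,4-dibromo-2,5-dimethoxy-3,6-bis(2-bromo-4-formylphenoxy)benzene F1.
- Baeyer–Villiger oxidation with mCPBA in CH2Cl2, where the para-aryloxy aryl group migrates, should give the bis(formate) 1,4-dibromo-2,5-dimethoxy-3,6-bis(2-bromo-4-formyloxyphenoxy)benzene F2.
- Methanolysis with K2CO3 in MeOH comes back to the route at 9, bypassing steps 4 and 5.

Step 5. The phenol being formed may undergo azo coupling with diazonium groups that have not yet reacted. The aryl radical may pick up hydrogen instead of oxygen, and the poorly water-soluble bis-salt may be converted at only one end.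
- The fallback replaces the aqueous oxygen transfer by a carbon–boron bond made in organic solvent.
- Setting out from 7, Sandmeyer-type borylation (tBuONO, B2pin2, MeCN, rt) should give the bis(pinacol boronate) 1,4-dibromo-2,5-dimethoxy-3,6-bis[2-bromo-4-(4,4,5,5-tetramethyl-1,3,2-dioxaborolan-2-yl)phenoxy]benzene F3.
- Oxidation with H2O2 and NaOH in THF/H2O at 0 °C comes back to the route at 9.

Step 6. Entry of the second bromine at the crowded C3', between OH and the C2' bromine, may be sluggish. Ipso attack at C1' may lead to oxidative loss of the aryloxy group.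
- The fallback lets the stronger amino director place the bromines before nitrogen is exchanged for oxygen.
- Setting out from 7, NBS (4.1 equiv) in DMF at 0 °C → rt should give 1,4-dibromo-2,5-dimethoxy-3,6-bis(4-amino-2,3,5-tribromophenoxy)benzene F4.
- Diazotisation of these weakly basic amines with NaNO2 in concentrated H2SO4/AcOH gives the bis(diazonium) bis(hydrogen sulfate) of the hexabromo diamine F5, which is not isolated.
- Room-temperature treatment with Cu2O and excess Cu(NO3)2 in water avoids the hot aqueous acid in which ortho bromide would be displaced, and comes back to the route at 10.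

**Further compounds**
F1 | step 3 | 1,4-dibromo-2,5-dimethoxy-3,6-bis(2-bromo-4-formylphenoxy)benzene | COc1c(Br)c(Oc2ccc(C=O)cc2Br)c(OC)c(Br)c1Oc1ccc(C=O)cc1Br
F2 | step 3 | 1,4-dibromo-2,5-dimethoxy-3,6-bis(2-bromo-4-formyloxyphenoxy)benzene | COc1c(Br)c(Oc2ccc(OC=O)cc2Br)c(OC)c(Br)c1Oc1ccc(OC=O)cc1Br
F3 | step 5 | 1,4-dibromo-2,5-dimethoxy-3,6-bis[2-bromo-4-(4,4,5,5-tetramethyl-1,3,2-dioxaborolan-2-yl)phenoxy]benzene | COc1c(Br)c(Oc2ccc(cc2Br)B2OC(C)(C)C(C)(C)O2)c(OC)c(Br)c1Oc1ccc(cc1Br)B1OC(C)(C)C(C)(C)O1
F4 | step 6 | 1,4-dibromo-2,5-dimethoxy-3,6-bis(4-amino-2,3,5-tribromophenoxy)benzene | COc1c(Br)c(Oc2cc(Br)c(N)c(Br)c2Br)c(OC)c(Br)c1Oc1cc(Br)c(N)c(Br)c1Br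
F5 | step 6 | bis(diazonium) bis(hydrogen sulfate) of the hexabromo diamine | COc1c(Br)c(Oc2cc(Br)c([N+]#N)c(Br)c2Br)c(OC)c(Br)c1Oc1cc(Br)c([N+]#N)c(Br)c1Br.OS(=O)(=O)[O-].OS(=O)(=O)[O-]
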